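**Balance first.** Substrate is conserved, so what the winter run holds on its plateau at 25.0 min, target 76.5% and side product A 5.5%, leaves 18.0% as side product B, which is 3.27 times side product A.

| setting | winter | summer | Monday's | Wednesday's | Sunday's | Thursday's |
|---|---|---|---|---|---|---|
| substrate | 0.020 M | 0.020 M | 0.020 M | 0.020 M (fed, over 2.0 min) | 0.020 M | 0.020 M (fed, over 20 min) |
| reagent | 0.040 M | 0.020 M | 0.0400 M | 0.0400 M | 0.0400 M (fed, over 20 min) | 0.0400 M |
| free catalyst | 18 µM | 18 µM | 18 µM | 18 µM | 18 µM | 18 µM |
| remark | run made earlier | run made earlier | everything together at the start | all else is in the flask from the start; the feed brings no volume worth counting | all else is in the flask from the start; the feed brings no volume worth counting | all else is in the flask from the start; the feed brings no volume worth counting |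
| time |  |  | 25 min | 25 min | 25 min | 25 min |

| run | time / min | target / % | side product A / % |
|---|---|---|---|
| winter | 4.00 | 52.8 | 3.5 |
| winter | 8.00 | 74.3 | 5.1 |
| winter | 12.0 | 75.8 | 5.1 |
| winter | 15.0 | 76.3 | 5.3 |
| winter | 20.0 | 75.1 | 4.9 |
| winter | 25.0 | 76.5 | 5.5 |
| summer | 0.667 | 7.7 | 0.7 |
| summer | 1.00 | 11.6 | 0.1 |
| summer | 1.50 | 16.4 | 0.8 |
| summer | 2.50 | 24.6 | 1.6 |
| summer | 5.00 | 39.7 | 3.8 |
| summer | 8.00 | 51.2 | 6.0 |

(standard deviation of a reading: 0.3 percentage points)

- in percentages every species weighs as the substrate in it: one side product B counts as two
- the numbers in the tables scatter by 0.3 percentage points (one standard deviation)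
- candidate steps: catalyst intermediate A -> catalyst intermediate B; catalyst intermediate D <-> free catalyst + target; substrate + target -> side product B; reagent + free catalyst -> catalyst intermediate A; substrate + by-product -> side product A; catalyst intermediate C -> by-product + catalyst intermediate D; substrate + catalyst intermediate B -> catalyst intermediate C

- which flask leads in share of target in target plus side product A ("all alike" within 1.5 percentage points) (Monday's / Wednesday's / Sunday's / Thursday's / all alike)
- share of target in target plus side product A at the end, Monday's
- share of target in target plus side product A at the end, Wednesday's
- share of target in target plus side product A at the end, Sunday's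
- share of target in target plus side product A at the end, Thursday's

**Shortest rung.** Taking that ratio as standing through the winter run, the balance leaves substrate at 32.2% after 4.00 min and 3.91% after 8.00 min. Between these two readings substrate falls by 0.0708 min⁻¹ of the charge, and the log-mean standing substrate divided by that rate gives a residence time τ of 1.90 min. Over the first 4.00 min the same ratio is 3.53 min, so τ is smaller at lower substrate and the decay is not first-order, which makes τ a mean over that stretch and not a constant.

**Longer rungs.** At the pace of the first winter reading the charge clears in t_c = 7.58 min. Wednesday's feed of 2.0 min is shorter, so Wednesday's should follow Monday's, and Monday's is the winter recipe. In Sunday's, at one reagent per turnover, the feed allows a clearing time of 10.0 min, longer than t_c. Thursday's feed brings 0.0500 min⁻¹ of the charge, less than that winter rate, so Thursday's substrate should stand lower than in that stretch, with τ below 1.90 min.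

**Overlap time.** Side product A needs substrate and by-product together, so its gain per unit turned over follows the standing substrate divided by the turnover rate, weighted by the fraction already turned over. This weighted wait is the overlap time Θ, which for substrate falling steadily is a sixth of the clearing time: 1.26 min in the winter recipe and 1.67 min in Sunday's. For a steady standing level it is half of τ, which puts Thursday's below 0.948 min. The ratio of side product A to target, 0.0719 in winter, scales with Θ. My own reckoning therefore gives 93.3% for Monday's and Wednesday's, 91.3% for Sunday's and something above 94.9% for Thursday's.

**Forecast.** The forecast, holding that “Thursday's keeps substrate low”, names Thursday's, with 93.6%, 93.9%, 89% and 96.5% for Monday's, Wednesday's, Sunday's and Thursday's.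

**Result.** Thursday's leads: Monday's gives 93.6%, Wednesday's 93.8%, Sunday's 88.9% and Thursday's 96.7%.

    catalyst intermediate A → catalyst intermediate B (k = 970 min⁻¹)
    catalyst intermediate D ⇌ free catalyst + target (K = 0.0320 M, k = 3400 min⁻¹)
    substrate + target → side product B (k = 4.70 L mol⁻¹ min⁻¹)
    reagent + free catalyst → catalyst intermediate A (k = 11000 L mol⁻¹ min⁻¹)
    substrate + by-product → side product A (k = 2.50 L mol⁻¹ min⁻¹)
    catalyst intermediate C → by-product + catalyst intermediate D (k = 15000 min⁻¹)
    substrate + catalyst intermediate B → catalyst intermediate C (k = 53000 L mol⁻¹ min⁻¹)

**Further flask.** Thursday's ends with side product B at 11.0%, against 18.7% in Monday's. The overlap time also serves a flask like Sunday's but charged with 0.0080 M of substrate. Its clearing time shrinks with the charge, and the ratio scales with the charge and with Θ, which gives 98.5%; that flask ends at 96.9%.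

Readings and results stem from a simulated flask on assumed constants.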